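**Retrosynthetic overview**
1. Target ⇐ C9–C11 bond by denitrative radical vinylation of a tertiary C9 nitro group with a preformed stannylvinyl butenolide; C18 ⇐ Stille methylation of a C4 enol triflate, which keeps Δ3 masked during osmylation.
2. 7β,8β-Diol ⇐ OsO4 on Δ7, anti to 6α-OAc; 6α-OAc ⇐ Luche reduction and acetylation of the ring-B enone.
3. Rings A and B ⇐ one organocatalytic operation on an acyclic yne-1,3-dione/nitroalkene: Michael addition C5→C10 closes ring A, then nitronate C9→ynone C8 (6-endo-dig) closes ring B.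
4. Acyclic precursor ⇐ boron aldol and oxidation of hex-4-yn-3-one with (E)-6-nitrohept-5-enal; the latter ⇐ cyclopentene (ozonolysis) and nitroethane (Henry).

Numbering: clerodane numbering throughout (ring carbons C1–C10, C5/C10 ring fusion; C17 on C8, C18 on C4, C19 on C5, C20 on C9); α = face of C19, β = face of H-10; "decal" = decalin skeleton.
Assumption: the quinidine-derived squaramide gives the absolute sense drawn in step 6; if it gives the opposite sense, the pseudo-enantiomeric quinine-derived catalyst is used instead.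

Step 1
Reactants: 1 cyclopentene
Product: 4 5,5-dimethoxypentanal, via 5-hydroperoxy-5-methoxypentanal 2 (not isolated), via 1-hydroperoxy-1,5,5-trimethoxypentane 3 (not isolated)
Conditions: O3, CH2Cl2/MeOH, −78 °C; TsOH (cat.), rt; NaHCO3, Me2S
Reagents that add atoms: ozone [O-][O+]=O; methanol CO
Why: Criegee ozonolysis in methanol gives an aldehyde and a methoxy hydroperoxide at the two termini, acid acetalizes only the free aldehyde, and Me2S then reduces the hydroperoxide terminus to the aldehyde (unsymmetrical ozonolysis); no stereocenter.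

Step 2
Reactants: 4 5,5-dimethoxypentanal; 5 nitroethane
Product: 8 (E)-7,7-dimethoxy-2-nitrohept-2-ene, via 7,7-dimethoxy-2-nitroheptan-3-ol 6 (not isolated), via 7,7-dimethoxy-2-nitroheptan-3-yl mesylate 7 (not isolated)
Conditions: EtNO2 (5 equiv), TMG (10 mol %), THF, 0 °C→rt; then MsCl, Et3N, CH2Cl2, −20 °C→rt
Reagents that add atoms: none
Why: Henry (nitroaldol) addition followed by mesylation and E1cB elimination gives the conjugated nitroalkene, the E isomer (chain trans to NO2) being thermodynamically favoured; the acetal is inert to base.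

Step 3
Reactants: 8 (E)-7,7-dimethoxy-2-nitrohept-2-ene
Product: 9 (E)-6-nitrohept-5-enal
Conditions: 1 M HCl, THF, rt
Reagents that add atoms: water O
Why: Acid-catalysed acetal hydrolysis; the nitroalkene tolerates dilute aqueous acid.

Step 4
Reactants: 9 (E)-6-nitrohept-5-enal; 10 hex-4-yn-3-one
Product: 13 (10E)-6-hydroxy-5-methyl-11-nitrododec-10-en-2-yn-4-one (syn/anti mixture), via dibutylboron (Z)-enolate 11 (not isolated), via boron aldolate 12 (not isolated)
Conditions: 10, n-Bu2BOTf, i-Pr2NEt, CH2Cl2, −78 °C; then 9, −78→−20 °C; MeOH/pH 7 buffer (no peroxide)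
Reagents that add atoms: none
Why: Boron-mediated aldol addition: the ethyl ketone has a single enolizable position and its boron enolate adds to the aldehyde far faster than to the nitroalkene; both new stereocenters are erased later, so their ratio is irrelevant.

Step 5
Reactants: 13 (10E)-6-hydroxy-5-methyl-11-nitrododec-10-en-2-yn-4-one
Product: 14 (10E)-5-methyl-11-nitrododec-10-en-2-yne-4,6-dione
Conditions: Dess–Martin periodinane, CH2Cl2, 0 °C→rt; rapid silica filtration, used at once
Reagents that add atoms: none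
Why: Dess–Martin oxidation of the β-hydroxy ketone to the 2-methyl-1,3-diketone under non-basic conditions, so that cyclization does not start before the chiral catalyst is present.

Step 6
Reactants: 14 (10E)-5-methyl-11-nitrododec-10-en-2-yne-4,6-dione
Product: 16 5α,8,9-trimethyl-9-nitro-10βH-decal-7-ene-4,6-dione (trans-fused; C9 epimers), via trans-2-(but-2-ynoyl)-2-methyl-3-(1-nitroethyl)cyclohexanone 15 (not isolated)
Conditions: quinidine-derived bifunctional squaramide (10 mol %), CH2Cl2 (0.02 M), −20 °C; then DBU (20 mol %), 0 °C→rt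
Reagents that add atoms: none
Why: Proposed new method: the catalyst deprotonates the 1,3-diketone (pKa about 11) and H-bonds the nitroalkene, so C5 adds to C10 through a 6-exo-trig chair in which the chelated U-shaped diketonate places the butynoyl group equatorial and C19 axial while the nitroalkene lies equatorial (trans-15, absolute sense from the catalyst), and the nitronate then adds 6-endo-dig to the ynone to close ring B as the enone; the closest known reactions are squaramide-catalysed Michael additions of 2-substituted 1,3-diketones to nitroalkenes and base-mediated nitro-Michael closure of nitroalkane/ynone adducts to 4-nitrocyclohex-2-enones (the C9 configuration is irrelevant because C9 becomes a radical in step 13).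

Step 7
Reactants: 16 5α,8,9-trimethyl-9-nitro-10βH-decal-7-ene-4,6-dione
Product: 18 5α,8,9-trimethyl-9-nitro-6-oxo-10βH-decala-3,7-dien-4-yl triflate, via potassium C3-enolate 17 (not isolated)
Conditions: KHMDS, THF, −78 °C; Comins' reagent, −78→−40 °C
Reagents that add atoms: Comins' reagent Clc1ccc(nc1)N(S(=O)(=O)C(F)(F)F)S(=O)(=O)C(F)(F)F
Why: Kinetic deprotonation occurs at C3 (C5 is quaternary and the enone has no α′-H), and O-sulfonylation gives the enol triflate, an electron-poor alkene that carries the future Δ3 through the osmylation untouched.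

Step 8
Reactants: 18 5α,8,9-trimethyl-9-nitro-6-oxo-10βH-decala-3,7-dien-4-yl triflate
Product: 19 6α-hydroxy-5α,8,9-trimethyl-9-nitro-10βH-decala-3,7-dien-4-yl triflate
Conditions: NaBH4, CeCl3·7H2O, MeOH, −78 °C
Reagents that add atoms: none
Why: Luche 1,2-reduction: hydride attacks the β-face, anti to the axial C19 methyl on the neighbouring C5, giving the equatorial 6α-alcohol (OH cis to C19).

Step 9
Reactants: 19 6α-hydroxy-5α,8,9-trimethyl-9-nitro-10βH-decala-3,7-dien-4-yl triflate
Product: 20 6α-acetoxy-5α,8,9-trimethyl-9-nitro-10βH-decala-3,7-dien-4-yl triflate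
Conditions: Ac2O, DMAP (cat.), pyridine, rt
Reagents that add atoms: acetic anhydride CC(=O)OC(C)=O
Why: DMAP-catalysed acylation of the hindered secondary allylic alcohol; no stereocenter is touched.

Step 10
Reactants: 20 6α-acetoxy-5α,8,9-trimethyl-9-nitro-10βH-decala-3,7-dien-4-yl triflate
Product: 21 6α-acetoxy-7β,8β-dihydroxy-5α,8α,9-trimethyl-9-nitro-10βH-decal-3-en-4-yl triflate
Conditions: OsO4 (10 mol %), NMO, citric acid, t-BuOH/H2O, rt
Reagents that add atoms: osmium tetroxide O=[Os](=O)(=O)=O; N-methylmorpholine N-oxide C[N+]1([O-])CCOCC1; water O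
Why: Upjohn syn-dihydroxylation of the only electron-rich alkene (the enol triflate is inert): OsO4 adds to the β-face, anti to the allylic 6α-acetate (Kishi's rule) and away from the α-axial C19 methyl and α-axial C9 substituent, setting 7β-OH and 8β-OH (C17 α).

Step 11
Reactants: 21 6α-acetoxy-7β,8β-dihydroxy-5α,8α,9-trimethyl-9-nitro-10βH-decal-3-en-4-yl triflate
Product: 22 6α-acetoxy-4,5α,8α,9-tetramethyl-9-nitro-10βH-decal-3-ene-7β,8β-diol
Conditions: Me4Sn, Pd2(dba)3 (5 mol %), AsPh3, LiCl, NMP, 60 °C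
Reagents that add atoms: tetramethylstannane C[Sn](C)(C)C
Why: Stille cross-coupling of the enol triflate installs C18 and unveils Δ3 under neutral conditions that do not provoke retro-Henry cleavage of the β-nitro alcohol; no stereocenter is touched.

Step 12
Reactants: 23 4-bromofuran-2(5H)-one; 24 (E)-1,2-bis(tributylstannyl)ethene
Product: 25 (E)-4-[2-(tributylstannyl)ethenyl]furan-2(5H)-one
Conditions: 24 (1.5 equiv), Pd(PPh3)4 (5 mol %), toluene, 80 °C
Reagents that add atoms: none
Why: Stille coupling of the vinyl bromide with excess distannane gives the mono-coupled stannyl diene with retention of E geometry.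

Step 13
Reactants: 22 6α-acetoxy-4,5α,8α,9-tetramethyl-9-nitro-10βH-decal-3-ene-7β,8β-diol; 25 (E)-4-[2-(tributylstannyl)ethenyl]furan-2(5H)-one
Product: 26 target CNP0279118.1, (11E)-6α-acetoxy-7β,8β-dihydroxycleroda-3,11,13-trien-15,16-olide (5α-CH3; 9α-CH3; 10β-H)
Conditions: 25 (3 equiv), AIBN (0.4 equiv, portions), (Bu3Sn)2 (10 mol %), PhH, 80 °C
Reagents that add atoms: none
Why: Proposed new method: Bu3Sn• removes the tertiary nitro group (tin-mediated denitration), the C9 radical adds to the tin-bearing terminus of 25 (δ-carbon of a dienoate, giving a lactone-stabilised allylic radical) and β-scission of Bu3Sn• gives the (E)-alkene and carries the chain, as in β-stannylacrylate radical vinylation and denitrative allylation with allylstannanes; the planar C9 radical is attacked on the β-face (equatorial trajectory) because the α-face is 1,3-diaxial to C19, so C20 ends α and the side chain β.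

**Compound list**
1 | cyclopentene | C1=CCCC1 | starting material
2 | 5-hydroperoxy-5-methoxypentanal (not isolated) | COC(OO)CCCC=O | intermediate
3 | 1-hydroperoxy-1,5,5-trimethoxypentane (not isolated) | COC(OO)CCCC(OC)OC | intermediate
4 | 5,5-dimethoxypentanal | COC(OC)CCCC=O | intermediate
5 | nitroethane | CC[N+](=O)[O-] | starting material
6 | 7,7-dimethoxy-2-nitroheptan-3-ol (not isolated) | COC(OC)CCCC(O)C(C)[N+](=O)[O-] | intermediate
7 | 7,7-dimethoxy-2-nitroheptan-3-yl mesylate (not isolated) | COC(OC)CCCC(OS(C)(=O)=O)C(C)[N+](=O)[O-] | intermediate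
8 | (E)-7,7-dimethoxy-2-nitrohept-2-ene | COC(OC)CCC/C=C(\C)[N+](=O)[O-] | intermediate
9 | (E)-6-nitrohept-5-enal | O=CCCC/C=C(\C)[N+](=O)[O-] | intermediate
10 | hex-4-yn-3-one | CCC(=O)C#CC | starting material
11 | dibutylboron (Z)-enolate of 10 (not isolated) | CCCCB(CCCC)O/C(=C\C)C#CC | intermediate
12 | dibutylboron aldolate of 13 (not isolated) | CCCCB(CCCC)OC(CCC/C=C(\C)[N+](=O)[O-])C(C)C(=O)C#CC | intermediate
13 | (10E)-6-hydroxy-5-methyl-11-nitrododec-10-en-2-yn-4-one (syn/anti mixture) | CC#CC(=O)C(C)C(O)CCC/C=C(\C)[N+](=O)[O-] | intermediate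
14 | (10E)-5-methyl-11-nitrododec-10-en-2-yne-4,6-dione | CC#CC(=O)C(C)C(=O)CCC/C=C(\C)[N+](=O)[O-] | intermediate
15 | trans-2-(but-2-ynoyl)-2-methyl-3-(1-nitroethyl)cyclohexanone (acyl and nitroethyl trans; not isolated) | [O-][N+](=O)C(C)[C@H]1CCCC(=O)[C@@]1(C(=O)C#CC)C | intermediate
16 | 5α,8,9-trimethyl-9-nitro-10βH-decal-7-ene-4,6-dione (trans-fused; C9 epimers) | O=C1C=C(C)C(C)([N+](=O)[O-])[C@H]2CCCC(=O)[C@]12C | intermediate
17 | potassium C3-enolate of 16 (not isolated) | [K+].O=C1C=C(C)C(C)([N+](=O)[O-])[C@H]2CCC=C([O-])[C@]12C | intermediate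
18 | 5α,8,9-trimethyl-9-nitro-6-oxo-10βH-decala-3,7-dien-4-yl triflate | O=C1C=C(C)C(C)([N+](=O)[O-])[C@H]2CCC=C(OS(=O)(=O)C(F)(F)F)[C@]12C | intermediate
19 | 6α-hydroxy-5α,8,9-trimethyl-9-nitro-10βH-decala-3,7-dien-4-yl triflate | O[C@H]1C=C(C)C(C)([N+](=O)[O-])[C@H]2CCC=C(OS(=O)(=O)C(F)(F)F)[C@]12C | intermediate
20 | 6α-acetoxy-5α,8,9-trimethyl-9-nitro-10βH-decala-3,7-dien-4-yl triflate | CC(=O)O[C@H]1C=C(C)C(C)([N+](=O)[O-])[C@H]2CCC=C(OS(=O)(=O)C(F)(F)F)[C@]12C | intermediate
21 | 6α-acetoxy-7β,8β-dihydroxy-5α,8α,9-trimethyl-9-nitro-10βH-decal-3-en-4-yl triflate | CC(=O)O[C@H]1[C@H](O)[C@](C)(O)C(C)([N+](=O)[O-])[C@H]2CCC=C(OS(=O)(=O)C(F)(F)F)[C@]12C | intermediate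
22 | 6α-acetoxy-4,5α,8α,9-tetramethyl-9-nitro-10βH-decal-3-ene-7β,8β-diol | CC(=O)O[C@H]1[C@H](O)[C@](C)(O)C(C)([N+](=O)[O-])[C@H]2CCC=C(C)[C@]12C | intermediate
23 | 4-bromofuran-2(5H)-one | BrC1=CC(=O)OC1 | starting material
24 | (E)-1,2-bis(tributylstannyl)ethene | CCCC[Sn](CCCC)(CCCC)/C=C/[Sn](CCCC)(CCCC)CCCC | starting material
25 | (E)-4-[2-(tributylstannyl)ethenyl]furan-2(5H)-one | CCCC[Sn](CCCC)(CCCC)/C=C/C1=CC(=O)OC1 | intermediate
26 | CNP0279118.1, (11E)-6α-acetoxy-7β,8β-dihydroxycleroda-3,11,13-trien-15,16-olide | CC(=O)O[C@H]1[C@H](O)[C@](C)(O)[C@](C)(/C=C/C2=CC(=O)OC2)[C@H]2CCC=C(C)[C@]12C | target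

**Totals**
Total steps: 13. Longest linear sequence: 12 (steps 1–11 and 13; step 12 is the side branch).

**Steps most likely to fail, with fallbacks**

Step 6 (bicyclization). Risks: O-cyclization of 14 to a 4-pyranone, addition of the catalyst amine to the ynone, a sluggish 6-endo-dig closure, and the unproven trans (C5/C10) and enantiofacial control. The fallback replaces the ynone acceptor by an enone; it sets out from 9 and returns at 18. Aldehyde 9 is taken through the same boron aldol with commercial (E)-hex-4-en-3-one to give (2E,10E)-6-hydroxy-5-methyl-11-nitrododeca-2,10-dien-4-one F1, which Dess–Martin periodinane oxidizes to (2E,10E)-5-methyl-11-nitrododeca-2,10-diene-4,6-dione F2. The same squaramide catalysis closes ring A, and the nitronate then closes ring B by 6-endo-trig Michael addition to the enone, giving 5α,8,9-trimethyl-9-nitro-10βH-decalin-4,6-dione F3. Kinetic enolization at the less hindered C3 (KHMDS, Comins' reagent, −78 °C) gives 5α,8,9-trimethyl-9-nitro-6-oxo-10βH-decal-3-en-4-yl triflate F4, and IBX (DMSO, 70 °C) dehydrogenates the remaining C6 ketone, which can enolize only towards C7, to give 18.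

Step 10 (dihydroxylation). Risk: the Δ7 alkene of 20 is hindered and deactivated by both the allylic acetate and the allylic nitro group. The fallback changes the order of events; it sets out from 19 and returns at 21. The free allylic alcohol 19 is dihydroxylated (OsO4 cat., NMO, again anti to the C6 oxygen) to 6α,7β,8β-trihydroxy-5α,8α,9-trimethyl-9-nitro-10βH-decal-3-en-4-yl triflate F5. The cis-7,8-diol is tied up as its 7,8-O-isopropylidene derivative F6 (2,2-dimethoxypropane, PPTS), the 6α-OH is acetylated to the 6α-acetoxy 7,8-acetonide F7 (Ac2O, DMAP), and the acetonide is removed (80% AcOH, 40 °C) to give 21.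

Step 13 (radical vinylation). Risk: the hindered C9 radical may be reduced rather than add to the tin-bearing carbon of 25. The fallback builds the side chain in two bonds; it sets out from 22 and returns at 26. Compound 22 is heated with the small acceptor (E)-1,2-bis(tributylstannyl)ethene 24 (AIBN, PhH, 80 °C), whose addition–fragmentation gives 6α-acetoxy-4,5α,8α,9α-tetramethyl-9β-[(E)-2-(tributylstannyl)ethenyl]-10βH-decal-3-ene-7β,8β-diol F8. F8 is then joined to 4-bromofuran-2(5H)-one 23 by Stille coupling (Pd2(dba)3, AsPh3, CuI, NMP, 50 °C) to give 26.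

**Further compounds**
F1 | step 6 | (2E,10E)-6-hydroxy-5-methyl-11-nitrododeca-2,10-dien-4-one | C/C=C/C(=O)C(C)C(O)CCC/C=C(\C)[N+](=O)[O-]
F2 | step 6 | (2E,10E)-5-methyl-11-nitrododeca-2,10-diene-4,6-dione | C/C=C/C(=O)C(C)C(=O)CCC/C=C(\C)[N+](=O)[O-]
F3 | step 6 | 5α,8,9-trimethyl-9-nitro-10βH-decalin-4,6-dione (trans-fused) | O=C1CC(C)C(C)([N+](=O)[O-])[C@H]2CCCC(=O)[C@]12C
F4 | step 6 | 5α,8,9-trimethyl-9-nitro-6-oxo-10βH-decal-3-en-4-yl triflate | O=C1CC(C)C(C)([N+](=O)[O-])[C@H]2CCC=C(OS(=O)(=O)C(F)(F)F)[C@]12C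
F5 | step 10 | 6α,7β,8β-trihydroxy-5α,8α,9-trimethyl-9-nitro-10βH-decal-3-en-4-yl triflate | O[C@H]1[C@H](O)[C@](C)(O)C(C)([N+](=O)[O-])[C@H]2CCC=C(OS(=O)(=O)C(F)(F)F)[C@]12C
F6 | step 10 | 7β,8β-O-isopropylidene derivative of F5 | O[C@H]1[C@@H]3OC(C)(C)O[C@]3(C)C(C)([N+](=O)[O-])[C@H]2CCC=C(OS(=O)(=O)C(F)(F)F)[C@]12C
F7 | step 10 | 6α-acetate of F6 | CC(=O)O[C@H]1[C@@H]3OC(C)(C)O[C@]3(C)C(C)([N+](=O)[O-])[C@H]2CCC=C(OS(=O)(=O)C(F)(F)F)[C@]12C
F8 | step 13 | 6α-acetoxy-4,5α,8α,9α-tetramethyl-9β-[(E)-2-(tributylstannyl)ethenyl]-10βH-decal-3-ene-7β,8β-diol | CC(=O)O[C@H]1[C@H](O)[C@](C)(O)[C@](C)(/C=C/[Sn](CCCC)(CCCC)CCCC)[C@H]2CCC=C(C)[C@]12C
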